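**Remarks on the chemistry.** Biogenetic numbering is used throughout: C1 lactone carbonyl, C2 its CH2, C3 the CH bearing the peroxide, C4 the quaternary carbon bearing the lactone oxygen, C5 the ring CH2, C6 the quaternary peroxide carbon, C7–C14 the side chain. In this numbering the target is (3R,4R,6R,8S,10E,12E). The sense of induction of the RAMP auxiliary is assumed from the usual behaviour of cyclohexanone hydrazones (the SAMP series would give the enantiomer of 10).

## Retrosynthetic overview

1. The diene is cut at C11–C12 (Negishi coupling of iodoalkene peroxylactone 27); before that the γ-lactone is closed and the C6 methyl is put onto a C6 methoxy peroxyketal.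
2. The C4 lactone oxygen and the C8 methyl are unmasked from a temporary cyclohexanone ring (C4–C(=O)–C8–C7–C6–C5) by Baeyer–Villiger oxidation, reduction and deoxygenation.
3. Key disconnection: the peroxide O–C6 bond together with the C3–C4 bond, a [3+3] union of the O–O–C3 unit of silyl peroxyacetal 18 with the C4–C5–C6 unit of enol silane ketal 14, giving 2,3-dioxabicyclo[3.3.1]nonanone 20.
4. Enabling feature: in the 1,2-dioxane ring C4 and C6 are both fully substituted and 1,3-related through the C5 methylene. In a cyclohexane-1,4-dione frame C6 is a ketal carbon (accepts the peroxide oxygen) and C4 the enolisable α-carbon (attacks C3), and the frame ties C4 to the pre-set C8 stereocentre.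
5. Ring order: temporary carbocycle (from 5; C8 by RAMP-hydrazone alkylation), 1,2-dioxane (step 11), carbocycle excised (steps 12–15), γ-lactone (step 17).

Key step: step 11

## Route

Step 1
Reactants: 1 prop-2-yn-1-ol
Product: 3 (E)-3-iodo-2-methylprop-2-en-1-ol, via alkenylalane 2 (not isolated)
Conditions: AlMe3 (3 equiv), Cp2ZrCl2 (0.25 equiv), CH2Cl2, 0 °C to rt; then I2, THF, −30 °C
Reagents that add atoms: trimethylaluminium C[Al](C)C; iodine II
Why: Zirconium-catalysed carboalumination adds methyl and aluminium syn across the alkyne with the metal on the terminal carbon, and iodinolysis with retention should give the E iodoalkene.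

Step 2
Reactants: 3 (E)-3-iodo-2-methylprop-2-en-1-ol
Product: 4 (E)-3-bromo-1-iodo-2-methylprop-1-ene
Conditions: CBr4, PPh3, CH2Cl2, 0 °C
Reagents that add atoms: carbon tetrabromide BrC(Br)(Br)Br
Why: Appel bromination of a primary allylic alcohol should proceed without touching the iodoalkene or its geometry.

Step 3
Reactants: 5 4,4-dimethoxycyclohexan-1-one; 6 (R)-1-amino-2-(methoxymethyl)pyrrolidine (RAMP)
Product: 7 RAMP hydrazone of 5
Conditions: neat, 4 Å molecular sieves, 60 °C
Reagents that add atoms: none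
Why: Hydrazone condensation of an unhindered ketone needs no acid, so the dimethyl ketal should survive.

Step 4
Reactants: 7 RAMP hydrazone of 5; 4 (E)-3-bromo-1-iodo-2-methylprop-1-ene
Product: 9 RAMP hydrazone of (S)-2-[(E)-3-iodo-2-methylallyl]-4,4-dimethoxycyclohexanone, via lithium azaenolate 8 (not isolated)
Conditions: LiN(iPr)2, THF, 0 °C; then 4, −100 °C to rt
Reagents that add atoms: none
Why: Auxiliary-controlled α-alkylation of a chiral hydrazone, in which the chelated azaenolate is attacked by the allylic bromide on the face away from the methoxymethyl arm, should set C8 (S in ketone 10).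

Step 5
Reactants: 9 RAMP hydrazone of (S)-2-[(E)-3-iodo-2-methylallyl]-4,4-dimethoxycyclohexanone
Product: 10 (S)-2-[(E)-3-iodo-2-methylprop-2-en-1-yl]-4,4-dimethoxycyclohexan-1-one
Conditions: CuCl2·2H2O, THF, aqueous phosphate buffer (pH 7), rt
Reagents that add atoms: water O
Why: Copper-assisted hydrolysis of the hydrazone near neutrality should free the ketone without epimerising the α-centre, opening the ketal or touching the iodoalkene.

Step 6
Reactants: 10 (S)-2-[(E)-3-iodo-2-methylprop-2-en-1-yl]-4,4-dimethoxycyclohexan-1-one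
Product: 12 (S)-6-[(E)-3-iodo-2-methylprop-2-en-1-yl]-4,4-dimethoxy-2-methylidenecyclohexan-1-one, via Mannich base 11 (not isolated)
Conditions: LiN(iPr)2, THF, −78 °C; dimethylmethyleneammonium iodide, −78 °C to rt; then MeI, Et2O; then aqueous NaHCO3, CH2Cl2
Reagents that add atoms: dimethylmethyleneammonium iodide C=[N+](C)C.[I-]
Why: Kinetic deprotonation occurs at the unsubstituted α-CH2, and the Mannich reaction, quaternisation and elimination sequence is a standard α-methylenation that leaves the C8 centre untouched.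

Step 7
Reactants: 12 (S)-6-[(E)-3-iodo-2-methylprop-2-en-1-yl]-4,4-dimethoxy-2-methylidenecyclohexan-1-one
Product: 14 {[(S)-6-((E)-3-iodo-2-methylprop-2-en-1-yl)-4,4-dimethoxy-2-methylcyclohex-1-en-1-yl]oxy}trimethylsilane, via lithium enolate 13 (not isolated)
Conditions: LiBH(sec-Bu)3, THF, −78 °C; then Me3SiCl, Et3N, −78 to 0 °C
Reagents that add atoms: chlorotrimethylsilane C[Si](C)(C)Cl
Why: Conjugate hydride addition to the β-unsubstituted exocyclic enone creates the C4 methyl and a regiodefined enolate, and O-silylation fixes the tetrasubstituted enol silane on the C4 side only.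

Step 8
Reactants: 15 (E)-hex-3-enedioic acid
Product: 16 di-tert-butyl (E)-hex-3-enedioate
Conditions: 2-methylpropene (excess), H2SO4 (cat.), CH2Cl2, rt, sealed vessel
Reagents that add atoms: 2-methylpropene CC(C)=C
Why: Acid-catalysed addition of the carboxylic acid to isobutylene is a standard tert-butyl ester formation.

Step 9
Reactants: 16 di-tert-butyl (E)-hex-3-enedioate
Product: 17 tert-butyl 3-hydroperoxy-3-methoxypropanoate (racemic)
Conditions: O3, CH2Cl2/MeOH (4:1), NaHCO3, −78 °C; N2 purge, no reductant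
Reagents that add atoms: ozone [O-][O+]=O; methanol CO
Why: Ozonolysis in methanol traps the carbonyl oxide as the α-methoxy hydroperoxide, and the symmetric alkene makes the direction of fragmentation irrelevant.

Step 10
Reactants: 17 tert-butyl 3-hydroperoxy-3-methoxypropanoate
Product: 18 tert-butyl 3-methoxy-3-(triethylsilylperoxy)propanoate (racemic)
Conditions: Et3SiCl, imidazole, DMF, 0 °C
Reagents that add atoms: chlorotriethylsilane CC[Si](Cl)(CC)CC
Why: O-silylation of a hydroperoxide with a silyl chloride and imidazole is routine and gives the protected peroxycarbenium precursor.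

Step 11
Reactants: 14 {[(S)-6-((E)-3-iodo-2-methylprop-2-en-1-yl)-4,4-dimethoxy-2-methylcyclohex-1-en-1-yl]oxy}trimethylsilane; 18 tert-butyl 3-methoxy-3-(triethylsilylperoxy)propanoate
Product: 20 tert-butyl 2-[7-((E)-3-iodo-2-methylallyl)-1-methoxy-5-methyl-6-oxo-2,3-dioxabicyclo[3.3.1]nonan-4-yl]acetate, via mixed peroxyketal 19 (not isolated)
Conditions: Me3SiOTf (0.3 equiv), 2,6-di-tert-butyl-4-methylpyridine (0.4 equiv), 4 Å molecular sieves, CH2Cl2 (0.02 M), −78 to −40 °C
Reagents that add atoms: none
Why: Proposed new method: the silyl triflate should ionise the C6 dimethyl ketal, the silylperoxy oxygen of 18 captures the oxocarbenium ion with loss of its silyl group (O–C6 bond, mixed peroxyketal 19), and ionisation of the C3 methoxy group then gives a peroxycarbenium ion that is attacked intramolecularly by the enol silane carbon C4 (C3–C4 bond), the two methoxysilanes returning the silyl triflate. The closest known reaction types are Lewis-acid-mediated additions of silyl enol ethers and alkenes to peroxycarbenium ions from silylperoxy acetals (peroxide-forming [3+2] annulations) and silyl-triflate-catalysed ketal–enol silane condensations; new is their union into a [3+3] annulation that builds a 1,2-dioxane. The dioxane closes through a six-membered chair transition state of the Mukaiyama–Prins type (6-endo-trig at the peroxycarbenium carbon, exo with respect to the enol double bond), which bridges C4 and C6 of the carbocycle to the bicyclo[3.3.1] skeleton. C4 is controlled by C8: the new bond must be axial on the face of the axial peroxy oxygen and anti to the C8 substituent, which ends exo; C3 is controlled by the E-peroxycarbenium geometry, which places CH2CO2tBu equatorial and cis to the C4–C(=O) bond that later becomes the lactone oxygen; C6 is fixed by the bridge (OMe exo). The step needs O-capture of the ketal cation before any intermolecular C–C bond formation and loss of methoxide rather than peroxide from C3; the hindered tetrasubstituted enol silane, reversible ketal exchange, high dilution and the better donor ability of the methoxy oxygen toward silicon should secure both.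

Step 12
Reactants: 20 tert-butyl 2-[7-((E)-3-iodo-2-methylallyl)-1-methoxy-5-methyl-6-oxo-2,3-dioxabicyclo[3.3.1]nonan-4-yl]acetate
Product: 21 tert-butyl 2-[4-((E)-3-iodo-2-methylallyl)-6-methoxy-1-methyl-3-oxo-2,7,8-trioxabicyclo[4.3.1]decan-9-yl]acetate
Conditions: mCPBA, NaHCO3, CH2Cl2, 0 °C to rt
Reagents that add atoms: mCPBA OOC(=O)c1cccc(Cl)c1
Why: In the Baeyer–Villiger oxidation the quaternary bridgehead C4 should migrate with retention in preference to the less substituted C8, which puts the oxygen on C4, while the dialkyl peroxide, the bridgehead ketal and the electron-poor iodoalkene should be inert to buffered peracid.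

Step 13
Reactants: 21 tert-butyl 2-[4-((E)-3-iodo-2-methylallyl)-6-methoxy-1-methyl-3-oxo-2,7,8-trioxabicyclo[4.3.1]decan-9-yl]acetate
Product: 22 tert-butyl 2-[4-hydroxy-6-((2S,4E)-2-(hydroxymethyl)-5-iodo-4-methylpent-4-enyl)-6-methoxy-4-methyl-1,2-dioxan-3-yl]acetate
Conditions: LiBH4, THF, 0 °C
Reagents that add atoms: none
Why: LiBH4 reduces the strained seven-membered lactone to the diol and so opens the temporary ring, whereas the tert-butyl ester, the peroxyketal and the dialkyl peroxide should survive a borohydride.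

Step 14
Reactants: 22 tert-butyl 2-[4-hydroxy-6-((2S,4E)-2-(hydroxymethyl)-5-iodo-4-methylpent-4-enyl)-6-methoxy-4-methyl-1,2-dioxan-3-yl]acetate
Product: 23 tert-butyl 2-[4-hydroxy-6-((2S,4E)-5-iodo-2-(iodomethyl)-4-methylpent-4-enyl)-6-methoxy-4-methyl-1,2-dioxan-3-yl]acetate
Conditions: PPh3, I2, imidazole (PPh3 and I2 premixed), CH2Cl2, 0 °C
Reagents that add atoms: iodine II
Why: Appel iodination converts only the primary alcohol, since the tertiary C4 hydroxyl cannot react, and premixing the phosphine with iodine leaves no free phosphine, so the brief buffered conditions should spare the peroxide.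

Step 15
Reactants: 23 tert-butyl 2-[4-hydroxy-6-((2S,4E)-5-iodo-2-(iodomethyl)-4-methylpent-4-enyl)-6-methoxy-4-methyl-1,2-dioxan-3-yl]acetate
Product: 24 tert-butyl 2-[4-hydroxy-6-((2S,4E)-5-iodo-2,4-dimethylpent-4-enyl)-6-methoxy-4-methyl-1,2-dioxan-3-yl]acetate
Conditions: NaBH4, DMSO, rt
Reagents that add atoms: none
Why: Hydride displacement of the primary iodide in a dipolar aprotic solvent (no radical intermediate that could attack the O–O bond) turns the former ring carbonyl carbon into the C8 methyl group and leaves the sp2 C–I bond untouched.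

Step 16
Reactants: 24 tert-butyl 2-[4-hydroxy-6-((2S,4E)-5-iodo-2,4-dimethylpent-4-enyl)-6-methoxy-4-methyl-1,2-dioxan-3-yl]acetate
Product: 25 tert-butyl 2-[4-hydroxy-6-((2S,4E)-5-iodo-2,4-dimethylpent-4-enyl)-4,6-dimethyl-1,2-dioxan-3-yl]acetate
Conditions: AlMe3 (5 equiv), CH2Cl2, −78 °C; then Me3SiOTf (1.2 equiv), −78 to −40 °C
Reagents that add atoms: trimethylaluminium C[Al](C)C
Why: Proposed new method: the silyl triflate should remove the exocyclic methoxy group to give the cyclic peroxycarbenium ion (O–C6 bond kept), which adopts the half-chair with the C4 aluminium alkoxide pseudoaxial and the C3 arm equatorial, so that methyl is delivered axially on the alkoxide face (chair-like attack assisted by the neighbouring O–AlMe2) and ends cis to the C4 oxygen with the side chain equatorial, as in the target; the closest known reaction types are Lewis-acid-mediated C-allylations of alkoxy-1,2-dioxolanes and -dioxanes through peroxycarbenium ions and AlMe3/silyl triflate methylation of cyclic acetals.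

Step 17
Reactants: 25 tert-butyl 2-[4-hydroxy-6-((2S,4E)-5-iodo-2,4-dimethylpent-4-enyl)-4,6-dimethyl-1,2-dioxan-3-yl]acetate
Product: 27 (3R,4aR,7aR)-3-[(2S,4E)-5-iodo-2,4-dimethylpent-4-en-1-yl]-3,4a-dimethyltetrahydrofuro[3,2-c][1,2]dioxin-6-one, via hydroxy acid 26 (not isolated)
Conditions: CF3CO2H, CH2Cl2, 0 °C to rt
Reagents that add atoms: none
Why: Acidolysis of the tert-butyl ester frees a γ-hydroxy acid that should lactonise spontaneously to the cis-fused γ-lactone, because the C3 arm and the C4 hydroxyl were set cis in step 11.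

Step 18
Reactants: 27 (3R,4aR,7aR)-3-[(2S,4E)-5-iodo-2,4-dimethylpent-4-en-1-yl]-3,4a-dimethyltetrahydrofuro[3,2-c][1,2]dioxin-6-one; 28 1-phenylbut-2-yne
Product: 31 target, via alkenylzirconocene 29 (not isolated), via alkenylzinc chloride 30 (not isolated)
Conditions: Cp2Zr(H)Cl, THF, rt (on 28); then ZnCl2, THF; then 27, Pd(PPh3)4 (5 mol %), rt
Reagents that add atoms: none
Why: Syn hydrozirconation places zirconium on the less hindered methyl-bearing alkyne carbon, and transmetalation to zinc followed by Negishi coupling with the E iodoalkene joins C11 to C12 with retention at both alkenes under neutral conditions that should spare the peroxylactone.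

## Compound list

1 | prop-2-yn-1-ol | C#CCO | starting material
2 | alkenylalane from carboalumination of 1 | C[Al](C)/C=C(\C)CO[Al](C)C | intermediate
3 | (E)-3-iodo-2-methylprop-2-en-1-ol | OC/C(C)=C/I | intermediate
4 | (E)-3-bromo-1-iodo-2-methylprop-1-ene | BrC/C(C)=C/I | intermediate
5 | 4,4-dimethoxycyclohexan-1-one | O=C1CCC(OC)(OC)CC1 | starting material
6 | (R)-1-amino-2-(methoxymethyl)pyrrolidine (RAMP) | COC[C@H]1CCCN1N | starting material
7 | (R)-N-(4,4-dimethoxycyclohexylidene)-2-(methoxymethyl)pyrrolidin-1-amine | COC[C@H]1CCCN1N=C1CCC(OC)(OC)CC1 | intermediate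
8 | lithium azaenolate of 7 | COC[C@H]1CCCN1N([Li])C1=CCC(OC)(OC)CC1 | intermediate
9 | RAMP hydrazone of (S)-2-[(E)-3-iodo-2-methylallyl]-4,4-dimethoxycyclohexanone (amino group anti to the substituted α-carbon) | COC[C@H]1CCCN1/N=C1\CCC(OC)(OC)C[C@@H]1C/C(C)=C/I | intermediate
10 | (S)-2-[(E)-3-iodo-2-methylprop-2-en-1-yl]-4,4-dimethoxycyclohexan-1-one | O=C1CCC(OC)(OC)C[C@@H]1C/C(C)=C/I | intermediate
11 | Mannich base, 6-(dimethylaminomethyl) derivative of 10 (mixture at the new CH) | CN(C)CC1CC(OC)(OC)C[C@H](C/C(C)=C/I)C1=O | intermediate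
12 | (S)-6-[(E)-3-iodo-2-methylprop-2-en-1-yl]-4,4-dimethoxy-2-methylidenecyclohexan-1-one | O=C1C(=C)CC(OC)(OC)C[C@@H]1C/C(C)=C/I | intermediate
13 | lithium enolate from conjugate reduction of 12 | [Li]OC1=C(C)CC(OC)(OC)C[C@@H]1C/C(C)=C/I | intermediate
14 | {[(S)-6-((E)-3-iodo-2-methylprop-2-en-1-yl)-4,4-dimethoxy-2-methylcyclohex-1-en-1-yl]oxy}trimethylsilane | C[Si](C)(C)OC1=C(C)CC(OC)(OC)C[C@@H]1C/C(C)=C/I | intermediate
15 | (E)-hex-3-enedioic acid | OC(=O)C/C=C/CC(=O)O | starting material
16 | di-tert-butyl (E)-hex-3-enedioate | CC(C)(C)OC(=O)C/C=C/CC(=O)OC(C)(C)C | intermediate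
17 | tert-butyl 3-hydroperoxy-3-methoxypropanoate (racemic) | CC(C)(C)OC(=O)CC(OC)OO | intermediate
18 | tert-butyl 3-methoxy-3-(triethylsilylperoxy)propanoate (racemic) | CC(C)(C)OC(=O)CC(OC)OO[Si](CC)(CC)CC | intermediate
19 | mixed peroxyketal of 14 and 18 at C6 (mixture at C6 and C3) | C[Si](C)(C)OC1=C(C)CC(OC)(OOC(OC)CC(=O)OC(C)(C)C)C[C@@H]1C/C(C)=C/I | intermediate
20 | tert-butyl 2-[7-((E)-3-iodo-2-methylallyl)-1-methoxy-5-methyl-6-oxo-2,3-dioxabicyclo[3.3.1]nonan-4-yl]acetate (acetate arm equatorial on the dioxane, allyl group exo; C3, C4, C8 as in the target) | O=C1[C@]2(C)C[C@@](OC)(OO[C@@H]2CC(=O)OC(C)(C)C)C[C@@H]1C/C(C)=C/I | intermediate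
21 | tert-butyl 2-[4-((E)-3-iodo-2-methylallyl)-6-methoxy-1-methyl-3-oxo-2,7,8-trioxabicyclo[4.3.1]decan-9-yl]acetate (seven-membered lactone with its ring oxygen on the methyl-bearing bridgehead) | O=C1O[C@]2(C)C[C@@](OC)(OO[C@@H]2CC(=O)OC(C)(C)C)C[C@@H]1C/C(C)=C/I | intermediate
22 | tert-butyl 2-[4-hydroxy-6-((2S,4E)-2-(hydroxymethyl)-5-iodo-4-methylpent-4-enyl)-6-methoxy-4-methyl-1,2-dioxan-3-yl]acetate (3-arm and 4-OH cis) | CO[C@]1(C[C@@H](CO)C/C(C)=C/I)C[C@@](C)(O)[C@@H](CC(=O)OC(C)(C)C)OO1 | intermediate
23 | tert-butyl 2-[4-hydroxy-6-((2S,4E)-5-iodo-2-(iodomethyl)-4-methylpent-4-enyl)-6-methoxy-4-methyl-1,2-dioxan-3-yl]acetate | CO[C@]1(C[C@@H](CI)C/C(C)=C/I)C[C@@](C)(O)[C@@H](CC(=O)OC(C)(C)C)OO1 | intermediate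
24 | tert-butyl 2-[4-hydroxy-6-((2S,4E)-5-iodo-2,4-dimethylpent-4-enyl)-6-methoxy-4-methyl-1,2-dioxan-3-yl]acetate | CO[C@]1(C[C@@H](C)C/C(C)=C/I)C[C@@](C)(O)[C@@H](CC(=O)OC(C)(C)C)OO1 | intermediate
25 | tert-butyl 2-[4-hydroxy-6-((2S,4E)-5-iodo-2,4-dimethylpent-4-enyl)-4,6-dimethyl-1,2-dioxan-3-yl]acetate (6-methyl cis to 4-OH) | C[C@@]1(C[C@@H](C)C/C(C)=C/I)C[C@@](C)(O)[C@@H](CC(=O)OC(C)(C)C)OO1 | intermediate
26 | 2-[4-hydroxy-6-((2S,4E)-5-iodo-2,4-dimethylpent-4-enyl)-4,6-dimethyl-1,2-dioxan-3-yl]acetic acid | C[C@@]1(C[C@@H](C)C/C(C)=C/I)C[C@@](C)(O)[C@@H](CC(=O)O)OO1 | intermediate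
27 | (3R,4aR,7aR)-3-[(2S,4E)-5-iodo-2,4-dimethylpent-4-en-1-yl]-3,4a-dimethyltetrahydrofuro[3,2-c][1,2]dioxin-6-one | I/C=C(\C)C[C@H](C)C[C@]1(C)C[C@@]2(C)OC(=O)C[C@H]2OO1 | intermediate
28 | 1-phenylbut-2-yne | CC#CCc1ccccc1 | starting material
29 | chlorobis(cyclopentadienyl)[(E)-4-phenylbut-2-en-2-yl]zirconium | Cl[Zr](/C(C)=C/Cc1ccccc1)(C1C=CC=C1)C1C=CC=C1 | intermediate
30 | [(E)-4-phenylbut-2-en-2-yl]zinc chloride | Cl[Zn]/C(C)=C/Cc1ccccc1 | intermediate
31 | (3R,4aR,7aR)-3,4a-dimethyl-3-[(2S,4E,6E)-2,4,6-trimethyl-8-phenylocta-4,6-dien-1-yl]tetrahydrofuro[3,2-c][1,2]dioxin-6-one | CC(=C\Cc1ccccc1)/C=C(\C)C[C@H](C)C[C@]1(C)C[C@@]2(C)OC(=O)C[C@H]2OO1 | target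

## Step count and risks

Total step count: 18. Longest linear sequence: 14 steps (from 1 through steps 1, 2, 4–7 and 11–18).

Steps most likely to fail:

1. Step 11 (proposed new method). The enol silane may form C–C bonds intermolecularly with ketal-derived oxocarbenium ions (oligomerisation), or the peroxyacetal may ionise by loss of the peroxide instead of methoxide. Fallback with known reaction types, setting out from 12 and returning at 20: the C3–C4 bond is made first by conjugate addition. The lithium enolate 13 (from 12 with LiBH(sec-Bu)3, no silylation) is added to tert-butyl propiolate (THF, −78 °C) to give tert-butyl (E)-3-[3-((E)-3-iodo-2-methylallyl)-5,5-dimethoxy-1-methyl-2-oxocyclohexyl]acrylate F1. Exchange of one ketal methoxy group for OOH (urea–H2O2, Sc(OTf)3 cat., MeOH/CH2Cl2) gives the methoxy hydroperoxy ketal F2. Amine-promoted intramolecular peroxy-Michael addition (Et2NH, CF3CH2OH) then closes the dioxane onto C3 and delivers 20; this addition is reversible, so the C3 epimers should converge on the equatorial one.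

2. Step 16 (proposed new method). The aluminium reagent may reduce or cleave the O–O bond, the ketal may ionise by loss of the ring peroxide oxygen, or methyl may enter on the wrong face. Fallback with known reaction types, setting out from 24 and returning at 27: hydrolysis and reduction (PPTS, acetone–H2O; then Me2S) open 24 to the keto diol F3. Non-basic methylenation (Zn, CH2Br2, TiCl4) gives the 1,1-disubstituted alkene F4. CF3CO2H gives the hydroxy lactone F5, and MsCl/Et3N the butenolide F6. Mukaiyama–Isayama peroxidation (Co(acac)2, O2, Et3SiH) gives the tertiary silyl peroxide F7 as both C6 epimers. Bu4NF/AcOH frees the hydroperoxide F8, and Et2NH/CF3CH2OH closes it by peroxy-Michael addition to 27, which would have to be separated from its C6 epimer because the radical peroxidation is not face-selective.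

3. Step 18. Regiocontrol in the hydrozirconation may be incomplete, and the organometallic or zerovalent palladium may slowly reduce the O–O bond or trigger β-elimination of the peroxide from the lactone. Fallback setting out from 28 and returning at 31: the coupling partner is made separately and purified. Hydrozirconation and iodinolysis of 28 give (E)-(3-iodobut-2-en-1-yl)benzene F9 (regioisomer removed); lithium–iodine exchange (t-BuLi) and Bu3SnCl give tributyl[(E)-4-phenylbut-2-en-2-yl]stannane F10. Stille coupling of F10 with 27 (Pd2(dba)3, AsPh3, CuI, DMF, rt) under neutral conditions gives 31.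

## Further compounds

F1 | step 11 | tert-butyl (E)-3-[3-((E)-3-iodo-2-methylallyl)-5,5-dimethoxy-1-methyl-2-oxocyclohexyl]acrylate (acrylate trans to the allyl group) | O=C1[C@@](C)(/C=C/C(=O)OC(C)(C)C)CC(OC)(OC)C[C@@H]1C/C(C)=C/I
F2 | step 11 | tert-butyl (E)-3-[5-hydroperoxy-3-((E)-3-iodo-2-methylallyl)-5-methoxy-1-methyl-2-oxocyclohexyl]acrylate (either ketal epimer) | O=C1[C@@](C)(/C=C/C(=O)OC(C)(C)C)CC(OC)(OO)C[C@@H]1C/C(C)=C/I
F3 | step 16 | tert-butyl (8S,10E)-3,4-dihydroxy-11-iodo-4,8,10-trimethyl-6-oxoundec-10-enoate (C3, C4 as in 24) | CC(C)(C)OC(=O)C[C@@H](O)[C@](C)(O)CC(=O)C[C@@H](C)C/C(C)=C/I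
F4 | step 16 | tert-butyl (8R,10E)-3,4-dihydroxy-11-iodo-4,8,10-trimethyl-6-methylideneundec-10-enoate | CC(C)(C)OC(=O)C[C@@H](O)[C@](C)(O)CC(=C)C[C@@H](C)C/C(C)=C/I
F5 | step 16 | 4-hydroxy-5-[(4R,6E)-7-iodo-4,6-dimethyl-2-methylidenehept-6-enyl]-5-methyldihydrofuran-2-one | O=C1C[C@@H](O)[C@@](C)(CC(=C)C[C@@H](C)C/C(C)=C/I)O1
F6 | step 16 | 5-[(4R,6E)-7-iodo-4,6-dimethyl-2-methylidenehept-6-enyl]-5-methylfuran-2(5H)-one | O=C1C=C[C@@](C)(CC(=C)C[C@@H](C)C/C(C)=C/I)O1
F7 | step 16 | 5-[(4S,6E)-7-iodo-2,4,6-trimethyl-2-(triethylsilylperoxy)hept-6-enyl]-5-methylfuran-2(5H)-one (both C6 epimers) | O=C1C=C[C@@](C)(CC(C)(OO[Si](CC)(CC)CC)C[C@@H](C)C/C(C)=C/I)O1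
F8 | step 16 | 5-[(4S,6E)-2-hydroperoxy-7-iodo-2,4,6-trimethylhept-6-enyl]-5-methylfuran-2(5H)-one (both C6 epimers) | O=C1C=C[C@@](C)(CC(C)(OO)C[C@@H](C)C/C(C)=C/I)O1
F9 | step 18 | (E)-(3-iodobut-2-en-1-yl)benzene | I/C(C)=C/Cc1ccccc1
F10 | step 18 | tributyl[(E)-4-phenylbut-2-en-2-yl]stannane | CCCC[Sn](CCCC)(CCCC)/C(C)=C/Cc1ccccc1
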